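**Retrosynthetic overview**

1. Ring C is made last: the (2S)-flavanone comes from a 2'-hydroxychalcone by catalyst-controlled 6-endo oxa-Michael closure. Only the phenol para to the lavandulyl group is free, which fixes the 6-lavandulyl pattern; MOM removal ends the route.
2. The chalcone is cut at the aryl–C(=O) bond: an aryllithium carrying ring A and the lavandulyl chain acylates a Weinreb cinnamamide carrying ring B and C2–C4 (late union of two halves).
3. The ring A half comes from a 2-bromo-4-iodo phloroglucinol tri-ether and (R)-lavandulylzinc iodide by iodide-selective Negishi coupling; the lavandulyl stereocentre is set by Evans deconjugative prenylation of a senecioyl imide.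
4. Both aromatic rings come from resorcinol through one shared phenol (Ir-catalysed C–H borylation/oxidation); ring B gains its three-carbon arm by ortho-lithiation/formylation and Knoevenagel–Doebner condensation.
5. Ring order: rings A and B are carried as benzene rings from resorcinol; ring C is the only ring built, at step 17.

The thiourea of step 17, quinine- or quinidine-derived, is chosen to give the 2S sense.

**Route**

Step 1
Reactants: 1 resorcinol (benzene-1,3-diol)
Product: 2 1,3-bis(methoxymethoxy)benzene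
Conditions: MOMCl, i-Pr2NEt, CH2Cl2, 0 °C → rt
Reagents that add atoms: chloromethyl methyl ether (MOMCl), COCCl
Why: Double O-alkylation of the phenol with MOMCl (Williamson-type acetal protection) gives a base-stable ether that later directs ortho-lithiation.

Step 2
Reactants: 2 1,3-bis(methoxymethoxy)benzene
Product: 4 3,5-bis(methoxymethoxy)phenol, via aryl pinacol boronate 3 (not isolated)
Conditions: [Ir(OMe)(cod)]2 (1.5 mol %), 4,4'-di-tert-butyl-2,2'-bipyridine (3 mol %), B2pin2, THF, 80 °C; then 30% H2O2, aq NaOH, 0 °C → rt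
Reagents that add atoms: hydrogen peroxide, OO
Why: Sterically governed iridium-catalysed C–H borylation (Hartwig–Miyaura type) takes the only C–H with no ortho neighbour, and oxidation of the C–B bond delivers the third, still free, oxygen.

Step 3
Reactants: 5 3-methylbut-2-enoyl chloride
Product: 6 (4R)-4-benzyl-3-(3-methylbut-2-enoyl)-1,3-oxazolidin-2-one
Conditions: (4R)-4-benzyl-1,3-oxazolidin-2-one, n-BuLi, THF, −78 °C; then 5, −78 → 0 °C
Reagents that add atoms: (4R)-4-benzyl-1,3-oxazolidin-2-one (Evans auxiliary), O=C1N[C@H](Cc2ccccc2)CO1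
Why: N-acylation of the lithiated Evans oxazolidinone by the acid chloride (nucleophilic acyl substitution) installs the auxiliary that later controls the lavandulyl centre.

Step 4
Reactants: 6 (4R)-4-benzyl-3-(3-methylbut-2-enoyl)-1,3-oxazolidin-2-one; 7 1-bromo-3-methylbut-2-ene (prenyl bromide)
Product: 9 (4R)-4-benzyl-3-[(2R)-5-methyl-2-(prop-1-en-2-yl)hex-4-enoyl]-1,3-oxazolidin-2-one, via sodium dienolate 8 (not isolated)
Conditions: NaN(SiMe3)2, THF, −78 °C; then 7, −78 → −40 °C
Reagents that add atoms: none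
Why: Evans asymmetric alkylation in its deconjugative form: γ-deprotonation gives the chelated Z-dienolate, and prenyl bromide attacks Cα on the face away from the benzyl group, setting the (2R) centre.

Step 5
Reactants: 9 (4R)-4-benzyl-3-[(2R)-5-methyl-2-(prop-1-en-2-yl)hex-4-enoyl]-1,3-oxazolidin-2-one
Product: 10 (2R)-5-methyl-2-(prop-1-en-2-yl)hex-4-en-1-ol [(R)-lavandulol]
Conditions: LiBH4, THF, 0 °C → rt
Reagents that add atoms: none
Why: Hydride reduction of the exocyclic imide carbonyl (reductive auxiliary cleavage) releases the alcohol under non-epimerising conditions and returns the auxiliary.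

Step 6
Reactants: 10 (R)-lavandulol
Product: 11 (3R)-3-(iodomethyl)-2,6-dimethylhepta-1,5-diene [(R)-lavandulyl iodide]
Conditions: PPh3, I2, imidazole, CH2Cl2, 0 °C → rt
Reagents that add atoms: iodine, II
Why: Appel-type iodination is an SN2 displacement at the primary carbon, so the adjacent stereocentre and both alkenes are untouched.

Step 7
Reactants: 4 3,5-bis(methoxymethoxy)phenol
Product: 12 [3,5-bis(methoxymethoxy)phenoxy]tri(propan-2-yl)silane
Conditions: TIPSCl, imidazole, DMF, rt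
Reagents that add atoms: chlorotri(propan-2-yl)silane (TIPSCl), CC(C)[Si](Cl)(C(C)C)C(C)C
Why: Silylation of the lone free phenol gives a bulky, non-directing TIPS ether that marks the future ring oxygen O1 and is later removed by fluoride alone.

Step 8
Reactants: 12 [3,5-bis(methoxymethoxy)phenoxy]tri(propan-2-yl)silane
Product: 14 [4-iodo-3,5-bis(methoxymethoxy)phenoxy]tri(propan-2-yl)silane, via aryllithium 13 (not isolated)
Conditions: n-BuLi, TMEDA, THF, 0 °C; then I2, −78 °C → rt
Reagents that add atoms: iodine, II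
Why: Directed ortho-metalation occurs at the carbon flanked by two MOM ethers (cooperative coordination, while the TIPS ether does not direct), and iodine traps the aryllithium.

Step 9
Reactants: 14 [4-iodo-3,5-bis(methoxymethoxy)phenoxy]tri(propan-2-yl)silane
Product: 15 [2-bromo-4-iodo-3,5-bis(methoxymethoxy)phenoxy]tri(propan-2-yl)silane
Conditions: NBS (1.0 equiv), MeCN, 0 °C, dark
Reagents that add atoms: N-bromosuccinimide, O=C1CCC(=O)N1Br
Why: Electrophilic aromatic bromination of the tri-oxygenated ring can only take one of the two equivalent remaining C–H positions, placing a bromide beside the TIPS ether for later exchange.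

Step 10
Reactants: 11 (R)-lavandulyl iodide; 15 [2-bromo-4-iodo-3,5-bis(methoxymethoxy)phenoxy]tri(propan-2-yl)silane
Product: 17 {2-bromo-3,5-bis(methoxymethoxy)-4-[(2S)-5-methyl-2-(prop-1-en-2-yl)hex-4-en-1-yl]phenoxy}tri(propan-2-yl)silane, via alkylzinc iodide 16 (not isolated)
Conditions: 11, Zn dust (activated with BrCH2CH2Br/Me3SiCl), LiCl, THF, 40 °C; then 15, Pd(OAc)2 (3 mol %), SPhos (6 mol %), THF, 25 °C
Reagents that add atoms: none
Why: Negishi coupling: zinc inserts into the primary iodide without touching the β-stereocentre, and zerovalent palladium adds to the C–I bond far faster than to the more hindered C–Br bond, so only the carbon between the MOM ethers is alkylated (the descriptor changes to S by priority only).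

Step 11
Reactants: 4 3,5-bis(methoxymethoxy)phenol
Product: 18 1,3,5-tris(methoxymethoxy)benzene
Conditions: MOMCl, i-Pr2NEt, CH2Cl2, 0 °C → rt
Reagents that add atoms: chloromethyl methyl ether (MOMCl), COCCl
Why: O-alkylation with MOMCl as in step 1 gives the symmetric tri-ether for ring B.

Step 12
Reactants: 18 1,3,5-tris(methoxymethoxy)benzene
Product: 21 2,4,6-tris(methoxymethoxy)benzaldehyde, via aryllithium 19 (not isolated), via lithium hemiaminolate 20 (not isolated)
Conditions: n-BuLi, TMEDA, THF, 0 °C; then DMF, 0 °C → rt; aq NH4Cl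
Reagents that add atoms: N,N-dimethylformamide, CN(C)C=O
Why: Directed ortho-metalation between two MOM ethers followed by formylation with DMF (Bouveault-type) gives the aldehyde when the hemiaminolate collapses at work-up.

Step 13
Reactants: 21 2,4,6-tris(methoxymethoxy)benzaldehyde; 22 malonic acid (propanedioic acid)
Product: 23 (2E)-3-[2,4,6-tris(methoxymethoxy)phenyl]prop-2-enoic acid
Conditions: pyridine, piperidine (cat.), 90 °C
Reagents that add atoms: none
Why: Knoevenagel–Doebner condensation with decarboxylation gives the (E)-cinnamic acid, and the pyridine medium keeps the MOM ethers intact.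

Step 14
Reactants: 23 (2E)-3-[2,4,6-tris(methoxymethoxy)phenyl]prop-2-enoic acid
Product: 25 (2E)-N-methoxy-N-methyl-3-[2,4,6-tris(methoxymethoxy)phenyl]prop-2-enamide, via acyl imidazolide 24 (not isolated)
Conditions: 1,1'-carbonyldiimidazole, THF, rt; then MeNH(OMe)·HCl, rt
Reagents that add atoms: N,O-dimethylhydroxylamine hydrochloride, CNOC.Cl
Why: Carboxyl activation as the acyl imidazolide and aminolysis (amide coupling) gives the Weinreb amide under neutral conditions.

Step 15
Reactants: 17 {2-bromo-3,5-bis(methoxymethoxy)-4-[(2S)-5-methyl-2-(prop-1-en-2-yl)hex-4-en-1-yl]phenoxy}tri(propan-2-yl)silane; 25 (2E)-N-methoxy-N-methyl-3-[2,4,6-tris(methoxymethoxy)phenyl]prop-2-enamide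
Product: 28 (2E)-1-{2,4-bis(methoxymethoxy)-3-[(2S)-5-methyl-2-(prop-1-en-2-yl)hex-4-en-1-yl]-6-{[tri(propan-2-yl)silyl]oxy}phenyl}-3-[2,4,6-tris(methoxymethoxy)phenyl]prop-2-en-1-one, via aryllithium 26 (not isolated), via lithium hemiaminolate 27 (not isolated)
Conditions: 17, t-BuLi (2.1 equiv), Et2O, −78 °C; then 25 in THF, −78 → −20 °C; aq NH4Cl
Reagents that add atoms: none
Why: Bromine–lithium exchange at −78 °C (faster than silyl migration) and Weinreb ketone synthesis: the chelated tetrahedral adduct survives until work-up, so the enone appears only after all aryllithium is quenched.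

Step 16
Reactants: 28 the TIPS-protected chalcone
Product: 29 (2E)-1-{6-hydroxy-2,4-bis(methoxymethoxy)-3-[(2S)-5-methyl-2-(prop-1-en-2-yl)hex-4-en-1-yl]phenyl}-3-[2,4,6-tris(methoxymethoxy)phenyl]prop-2-en-1-one
Conditions: Bu4NF, AcOH (1:1), THF, 0 °C
Reagents that add atoms: none
Why: Fluoride-induced desilylation, buffered with AcOH so the liberated phenol does not cyclise without stereocontrol, frees only O1 while all five MOM ethers stay.

Step 17
Reactants: 29 the 2'-hydroxychalcone
Product: 30 (2S)-5,7-bis(methoxymethoxy)-6-[(2S)-5-methyl-2-(prop-1-en-2-yl)hex-4-en-1-yl]-2-[2,4,6-tris(methoxymethoxy)phenyl]-2,3-dihydro-4H-chromen-4-one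
Conditions: N-[3,5-bis(trifluoromethyl)phenyl]thiourea of 9-amino-9-deoxy-epi-quinine or 9-amino-9-deoxy-epi-quinidine (15 mol %, the pseudo-enantiomer that gives 2S), toluene, 0 °C → rt
Reagents that add atoms: none
Why: Catalytic asymmetric intramolecular oxa-Michael addition (6-endo-trig): the quinuclidine nitrogen activates the phenol while the thiourea binds the enone carbonyl, closing ring C on one enone face to set (2S); the minor C2 epimer is a diastereomer and is removed by chromatography.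

Step 18
Reactants: 30 the penta-MOM flavanone
Product: 31 (2S)-5,7-dihydroxy-6-[(2S)-5-methyl-2-(prop-1-en-2-yl)hex-4-en-1-yl]-2-(2,4,6-trihydroxyphenyl)-2,3-dihydro-4H-chromen-4-one (CNP0107340.1)
Conditions: 1.25 M HCl in MeOH, THF, 0 → 35 °C, monitored by HPLC; NaHCO3 quench
Reagents that add atoms: none
Why: Acid-catalysed methanolysis of the five aryl MOM acetals (transacetalisation to dimethoxymethane) under mild, monitored conditions frees the phenols without ionising C2 or cyclising the lavandulyl chain.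

**Compound list**

1 | resorcinol | Oc1cccc(O)c1 | starting material
2 | 1,3-bis(methoxymethoxy)benzene | COCOc1cccc(OCOC)c1 | intermediate
3 | 2-[3,5-bis(methoxymethoxy)phenyl]-4,4,5,5-tetramethyl-1,3,2-dioxaborolane | COCOc1cc(OCOC)cc(c1)B1OC(C)(C)C(C)(C)O1 | intermediate (not isolated)
4 | 3,5-bis(methoxymethoxy)phenol | COCOc1cc(O)cc(OCOC)c1 | intermediate
5 | 3-methylbut-2-enoyl chloride | CC(C)=CC(Cl)=O | starting material
6 | (4R)-4-benzyl-3-(3-methylbut-2-enoyl)-1,3-oxazolidin-2-one | CC(C)=CC(=O)N1[C@H](Cc2ccccc2)COC1=O | intermediate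
7 | 1-bromo-3-methylbut-2-ene | CC(C)=CCBr | starting material
8 | sodium (1Z)-1-[(4R)-4-benzyl-2-oxo-1,3-oxazolidin-3-yl]-3-methylbuta-1,3-dien-1-olate | C=C(C)/C=C(\[O-])N1[C@H](Cc2ccccc2)COC1=O.[Na+] | intermediate (not isolated)
9 | (4R)-4-benzyl-3-[(2R)-5-methyl-2-(prop-1-en-2-yl)hex-4-enoyl]-1,3-oxazolidin-2-one | C=C(C)[C@@H](CC=C(C)C)C(=O)N1[C@H](Cc2ccccc2)COC1=O | intermediate
10 | (2R)-5-methyl-2-(prop-1-en-2-yl)hex-4-en-1-ol | C=C(C)[C@@H](CC=C(C)C)CO | intermediate
11 | (3R)-3-(iodomethyl)-2,6-dimethylhepta-1,5-diene | C=C(C)[C@@H](CC=C(C)C)CI | intermediate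
12 | [3,5-bis(methoxymethoxy)phenoxy]tri(propan-2-yl)silane | COCOc1cc(O[Si](C(C)C)(C(C)C)C(C)C)cc(OCOC)c1 | intermediate
13 | [2,6-bis(methoxymethoxy)-4-{[tri(propan-2-yl)silyl]oxy}phenyl]lithium | [Li]c1c(OCOC)cc(O[Si](C(C)C)(C(C)C)C(C)C)cc1OCOC | intermediate (not isolated)
14 | [4-iodo-3,5-bis(methoxymethoxy)phenoxy]tri(propan-2-yl)silane | Ic1c(OCOC)cc(O[Si](C(C)C)(C(C)C)C(C)C)cc1OCOC | intermediate
15 | [2-bromo-4-iodo-3,5-bis(methoxymethoxy)phenoxy]tri(propan-2-yl)silane | COCOc1cc(O[Si](C(C)C)(C(C)C)C(C)C)c(Br)c(OCOC)c1I | intermediate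
16 | [(2R)-5-methyl-2-(prop-1-en-2-yl)hex-4-en-1-yl]zinc iodide | C=C(C)[C@@H](CC=C(C)C)C[Zn]I | intermediate (not isolated)
17 | {2-bromo-3,5-bis(methoxymethoxy)-4-[(2S)-5-methyl-2-(prop-1-en-2-yl)hex-4-en-1-yl]phenoxy}tri(propan-2-yl)silane | C=C(C)[C@@H](CC=C(C)C)Cc1c(OCOC)cc(O[Si](C(C)C)(C(C)C)C(C)C)c(Br)c1OCOC | intermediate
18 | 1,3,5-tris(methoxymethoxy)benzene | COCOc1cc(OCOC)cc(OCOC)c1 | intermediate
19 | [2,4,6-tris(methoxymethoxy)phenyl]lithium | [Li]c1c(OCOC)cc(OCOC)cc1OCOC | intermediate (not isolated)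
20 | lithium (dimethylamino)[2,4,6-tris(methoxymethoxy)phenyl]methanolate | [Li+].[O-]C(N(C)C)c1c(OCOC)cc(OCOC)cc1OCOC | intermediate (not isolated)
21 | 2,4,6-tris(methoxymethoxy)benzaldehyde | O=Cc1c(OCOC)cc(OCOC)cc1OCOC | intermediate
22 | malonic acid | OC(=O)CC(=O)O | starting material
23 | (2E)-3-[2,4,6-tris(methoxymethoxy)phenyl]prop-2-enoic acid | OC(=O)/C=C/c1c(OCOC)cc(OCOC)cc1OCOC | intermediate
24 | (2E)-1-(1H-imidazol-1-yl)-3-[2,4,6-tris(methoxymethoxy)phenyl]prop-2-en-1-one | O=C(/C=C/c1c(OCOC)cc(OCOC)cc1OCOC)n1ccnc1 | intermediate (not isolated)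
25 | (2E)-N-methoxy-N-methyl-3-[2,4,6-tris(methoxymethoxy)phenyl]prop-2-enamide | CON(C)C(=O)/C=C/c1c(OCOC)cc(OCOC)cc1OCOC | intermediate
26 | [2,4-bis(methoxymethoxy)-3-[(2S)-5-methyl-2-(prop-1-en-2-yl)hex-4-en-1-yl]-6-{[tri(propan-2-yl)silyl]oxy}phenyl]lithium | C=C(C)[C@@H](CC=C(C)C)Cc1c(OCOC)cc(O[Si](C(C)C)(C(C)C)C(C)C)c([Li])c1OCOC | intermediate (not isolated)
27 | lithium (2E)-1-{2,4-bis(methoxymethoxy)-3-[(2S)-5-methyl-2-(prop-1-en-2-yl)hex-4-en-1-yl]-6-{[tri(propan-2-yl)silyl]oxy}phenyl}-1-[methoxy(methyl)amino]-3-[2,4,6-tris(methoxymethoxy)phenyl]prop-2-en-1-olate (both configurations at the new carbon) | C=C(C)[C@@H](CC=C(C)C)Cc1c(OCOC)cc(O[Si](C(C)C)(C(C)C)C(C)C)c(C([O-])(/C=C/c2c(OCOC)cc(OCOC)cc2OCOC)N(C)OC)c1OCOC.[Li+] | intermediate (not isolated)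
28 | (2E)-1-{2,4-bis(methoxymethoxy)-3-[(2S)-5-methyl-2-(prop-1-en-2-yl)hex-4-en-1-yl]-6-{[tri(propan-2-yl)silyl]oxy}phenyl}-3-[2,4,6-tris(methoxymethoxy)phenyl]prop-2-en-1-one | C=C(C)[C@@H](CC=C(C)C)Cc1c(OCOC)cc(O[Si](C(C)C)(C(C)C)C(C)C)c(C(=O)/C=C/c2c(OCOC)cc(OCOC)cc2OCOC)c1OCOC | intermediate
29 | (2E)-1-{6-hydroxy-2,4-bis(methoxymethoxy)-3-[(2S)-5-methyl-2-(prop-1-en-2-yl)hex-4-en-1-yl]phenyl}-3-[2,4,6-tris(methoxymethoxy)phenyl]prop-2-en-1-one | C=C(C)[C@@H](CC=C(C)C)Cc1c(OCOC)cc(O)c(C(=O)/C=C/c2c(OCOC)cc(OCOC)cc2OCOC)c1OCOC | intermediate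
30 | (2S)-5,7-bis(methoxymethoxy)-6-[(2S)-5-methyl-2-(prop-1-en-2-yl)hex-4-en-1-yl]-2-[2,4,6-tris(methoxymethoxy)phenyl]-2,3-dihydro-4H-chromen-4-one | C=C(C)[C@@H](CC=C(C)C)Cc1c(OCOC)cc2c(c1OCOC)C(=O)C[C@@H](c1c(OCOC)cc(OCOC)cc1OCOC)O2 | intermediate
31 | (2S)-5,7-dihydroxy-6-[(2S)-5-methyl-2-(prop-1-en-2-yl)hex-4-en-1-yl]-2-(2,4,6-trihydroxyphenyl)-2,3-dihydro-4H-chromen-4-one | C=C(C)[C@@H](CC=C(C)C)Cc1c(O)cc2c(c1O)C(=O)C[C@@H](c1c(O)cc(O)cc1O)O2 | target

**Step count and risks**

Total step count: 18.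
Longest linear sequence: 10 steps (1, 2, 7, 8, 9, 10, 15, 16, 17, 18; the ring B arm 1, 2, 11, 12, 13, 14, 15, 16, 17, 18 is equally long; the lavandulyl arm is 9).

The three steps most likely to fail:

Step 10 (Negishi coupling). The aryl iodide carries two ortho ethers, the alkylzinc is β-branched with an allylic β-hydrogen (β-hydride elimination, alkene migration), and some insertion into the C–Br bond is possible. The fallback replaces cross-coupling by a polar alkylation. It sets out from 12, which is lithiated to 13 exactly as in step 8. Alcohol 10 is converted (Tf2O, 2,6-lutidine, CH2Cl2, −78 °C, used cold) into (2R)-5-methyl-2-(prop-1-en-2-yl)hex-4-en-1-yl trifluoromethanesulfonate F1. Aryllithium 13 displaces the primary triflate (THF, −78 → −20 °C) to give {3,5-bis(methoxymethoxy)-4-[(2S)-5-methyl-2-(prop-1-en-2-yl)hex-4-en-1-yl]phenoxy}tri(propan-2-yl)silane F2. Ortho-lithiation of F2 beside its MOM ether (s-BuLi, TMEDA, THF, −78 °C) gives aryllithium 26 directly, where the route is rejoined; compounds 14, 15 and 17 are bypassed.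

Step 17 (asymmetric oxa-Michael). The enone is electron-rich and its β-aryl group is doubly ortho-substituted, so rate and selectivity may be poor, and the closure is reversible under base. The fallback separates ring closure from stereocontrol. It sets out from 29: NaOAc in refluxing EtOH closes ring C without selectivity to give 30 together with its epimer (2R)-5,7-bis(methoxymethoxy)-6-[(2S)-5-methyl-2-(prop-1-en-2-yl)hex-4-en-1-yl]-2-[2,4,6-tris(methoxymethoxy)phenyl]-2,3-dihydro-4H-chromen-4-one F3. The mixture is then resolved kinetically by asymmetric transfer hydrogenation (RuCl[(R,R)-TsDPEN](p-cymene), 2 mol %, HCO2H/Et3N 5:2, EtOAc, rt, stopped near half conversion). The (R,R)-catalyst is expected to reduce F3 faster, from the face opposite its aryl group, to the cis alcohol (2R,4R)-5,7-bis(methoxymethoxy)-6-[(2S)-5-methyl-2-(prop-1-en-2-yl)hex-4-en-1-yl]-2-[2,4,6-tris(methoxymethoxy)phenyl]-3,4-dihydro-2H-chromen-4-ol F4. Unreduced 30 is separated by chromatography, and the route is rejoined at 30. F4 can be oxidised back to F3 (Dess–Martin periodinane) and re-equilibrated through 29.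

Step 18 (global MOM removal). Protic acid can ionise the C2–O1 bond next to the tri-oxygenated ring B (epimerisation, 6-/8-isomer exchange) and can add the freed 5- or 7-OH to the isopropenyl group (chroman formation). The fallback avoids protic acid by silyl transfer. It sets out from 30: Et3SiOTf and 2,2'-bipyridyl (CH2Cl2, 0 °C → rt) exchange each aryl MOM ether for a silyl ether to give (2S)-6-[(2S)-5-methyl-2-(prop-1-en-2-yl)hex-4-en-1-yl]-5,7-bis(triethylsilyloxy)-2-[2,4,6-tris(triethylsilyloxy)phenyl]-2,3-dihydro-4H-chromen-4-one F5, isolated after neutral work-up. Et3N·3HF in THF at 0 °C then gives 31.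

**Further compounds**

F1 | step 10 | (2R)-5-methyl-2-(prop-1-en-2-yl)hex-4-en-1-yl trifluoromethanesulfonate | C=C(C)[C@@H](CC=C(C)C)COS(=O)(=O)C(F)(F)F
F2 | step 10 | {3,5-bis(methoxymethoxy)-4-[(2S)-5-methyl-2-(prop-1-en-2-yl)hex-4-en-1-yl]phenoxy}tri(propan-2-yl)silane | C=C(C)[C@@H](CC=C(C)C)Cc1c(OCOC)cc(O[Si](C(C)C)(C(C)C)C(C)C)cc1OCOC
F3 | step 17 | (2R)-5,7-bis(methoxymethoxy)-6-[(2S)-5-methyl-2-(prop-1-en-2-yl)hex-4-en-1-yl]-2-[2,4,6-tris(methoxymethoxy)phenyl]-2,3-dihydro-4H-chromen-4-one | C=C(C)[C@@H](CC=C(C)C)Cc1c(OCOC)cc2c(c1OCOC)C(=O)C[C@H](c1c(OCOC)cc(OCOC)cc1OCOC)O2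
F4 | step 17 | (2R,4R)-5,7-bis(methoxymethoxy)-6-[(2S)-5-methyl-2-(prop-1-en-2-yl)hex-4-en-1-yl]-2-[2,4,6-tris(methoxymethoxy)phenyl]-3,4-dihydro-2H-chromen-4-ol | C=C(C)[C@@H](CC=C(C)C)Cc1c(OCOC)cc2c(c1OCOC)[C@H](O)C[C@H](c1c(OCOC)cc(OCOC)cc1OCOC)O2
F5 | step 18 | (2S)-6-[(2S)-5-methyl-2-(prop-1-en-2-yl)hex-4-en-1-yl]-5,7-bis(triethylsilyloxy)-2-[2,4,6-tris(triethylsilyloxy)phenyl]-2,3-dihydro-4H-chromen-4-one | C=C(C)[C@@H](CC=C(C)C)Cc1c(O[Si](CC)(CC)CC)cc2c(c1O[Si](CC)(CC)CC)C(=O)C[C@@H](c1c(O[Si](CC)(CC)CC)cc(O[Si](CC)(CC)CC)cc1O[Si](CC)(CC)CC)O2
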